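**Plan**

1. Numbering is that of 3,7-dioxabicyclo[3.3.0]octane: C1 is the ring-fusion carbon with OH, C2 and C6 are the benzylic carbons, C4 and C8 the OCH2 carbons, C5 the ring-fusion CH. Ring A is C1, C2, O3, C4, C5; ring B is C1, C5, C6, O7, C8.
2. Retrosynthetic cuts: the two phenol O–S bonds; the C6–H bond of ring B (back to an aryl ketone and the C8 alcohol); the C8 methylene (back to a γ-lactone carbonyl); then C1–C2 and C4–C5 of ring A together.
3. Enabling feature: ring A holds the unit C2–O3–C4 (benzylic CH, ring oxygen, OCH2), and its two carbons are bonded to the adjacent ring-fusion carbons C1 and C5. This is the retron of a carbonyl ylide ArCH=O(+)–CH2(−) adding to a C1=C5 alkene, here the C3=C4 bond of a 3-acetoxy-5-aryl-butenolide. Its lactone carbonyl (later C8H2) activates the alkene and its enol oxygen becomes the C1 hydroxyl.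
4. Forward order: vanillin mesylate gives the butenolide (ring B at lactone level) by asymmetric 2-(ethoxycarbonyl)allylation, ozonolysis and enol acetylation. The same aldehyde gives the α-chloro silylmethyl ether. The [3+2] step builds ring A. Lactone reduction, benzylic oxidation and reductive etherification rebuild ring B, and the mesylates come off last.
5. Stereochemistry: the catalytic allylation sets C5 of the butenolide (S). This centre steers the dipole to the opposite face (C1 and C5 of the bicycle), and the exo mode sets C2. The centre would leave the C6 aryl exo, so it is then erased by oxidation and re-set by hydride delivery to the convex face, which gives the endo C6 aryl of the target.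

Key step: step 6

Remark: Ar = 4-(methanesulfonyloxy)-3-methoxyphenyl in the step names below; full names and SMILES are in the compound list.

**Route**

Step 1
Reactants: 1 vanillin
Product: 2 4-formyl-2-methoxyphenyl methanesulfonate
Conditions: MsCl, Et3N, CH2Cl2, 0 °C
Reagents that add atoms: methanesulfonyl chloride, CS(=O)(=O)Cl
Why: O-sulfonylation of the phenol gives a mesylate that should withstand HCl, fluoride, borohydride and Lewis acid, deactivates the arene toward ozone and benzylic ionisation, and is removable at the end.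

Step 2
Reactants: 2 4-formyl-2-methoxyphenyl methanesulfonate; 3 ethyl 2-(bromomethyl)prop-2-enoate
Product: 5 (5S)-5-Ar-3-methylideneoxolan-2-one, via hydroxy ester 4 (not isolated)
Conditions: CrCl2 (10 mol %), chiral 1,8-bis(oxazolinyl)carbazole ligand (12 mol %), Mn powder, Me3SiCl, i-Pr2NEt (20 mol %), THF, rt; then 1 M HCl, THF; TsOH (5 mol %), toluene, 50 °C
Reagents that add atoms: none
Why: In this catalytic enantioselective Nozaki–Hiyama–Kishi-type 2-(alkoxycarbonyl)allylation the allylchromium species formed from 3 adds to one enantiotopic face of the aldehyde inside the chiral ligand sphere through a closed six-membered transition state, Mn returns chromium to the divalent state, Me3SiCl frees it from the alkoxide, acid closes the γ-lactone, and the ligand antipode is chosen to give the S centre.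

Step 3
Reactants: 5 (5S)-5-Ar-3-methylideneoxolan-2-one
Product: 8 (5S)-3-hydroxy-5-Ar-furan-2(5H)-one, via spiro ozonide 6 (not isolated), via dioxo lactone 7 (not isolated)
Conditions: O3, CH2Cl2, −78 °C; then Me2S, −78 °C to rt
Reagents that add atoms: ozone, [O-][O+]=O
Why: Ozonolysis of the exocyclic alkene with reductive work-up should give the 2,3-dioxo lactone, which enolises toward C4 to the conjugated 3-hydroxybutenolide without involving the C5 stereocentre, the sulfonyloxy arene being too electron-poor to compete for ozone.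

Step 4
Reactants: 8 (5S)-3-hydroxy-5-Ar-furan-2(5H)-one
Product: 9 (5S)-5-Ar-2-oxo-2,5-dihydrofuran-3-yl acetate
Conditions: Ac2O, pyridine, CH2Cl2, 0 °C
Reagents that add atoms: acetic anhydride, CC(=O)OC(C)=O
Why: O-acylation of the acidic enol hydroxyl (enol ester formation) under weakly basic conditions should leave C5 untouched and gives an acetate that keeps the alkene electron-poor and is lost in the later hydride step to free the tertiary alcohol.

Step 5
Reactants: 2 4-formyl-2-methoxyphenyl methanesulfonate; 10 (trimethylsilyl)methanol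
Product: 11 4-{chloro[(trimethylsilyl)methoxy]methyl}-2-methoxyphenyl methanesulfonate (racemic)
Conditions: HCl (gas), MgSO4, CH2Cl2, 0 °C; volatiles removed, used crude
Reagents that add atoms: hydrogen chloride, Cl
Why: This is α-chloro ether formation from an aldehyde, an alcohol and HCl (hemiacetal, then chloride for hydroxide through the oxocarbenium ion), and the chlorine-bearing carbon, formed racemic, becomes trigonal in step 6.

Step 6
Reactants: 9 (5S)-5-Ar-2-oxo-2,5-dihydrofuran-3-yl acetate; 11 4-{chloro[(trimethylsilyl)methoxy]methyl}-2-methoxyphenyl methanesulfonate (2 equiv)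
Product: 13 (1R,2R,5R,6S)-1-acetoxy-2,6-di-Ar-3,7-dioxabicyclo[3.3.0]octan-8-one, via carbonyl ylide 12 (not isolated)
Conditions: CsF (2.5 equiv), MeCN, 0 °C to rt
Reagents that add atoms: none
Why: Fluoride attacks silicon of 11 (or of the oxocarbenium chloride in equilibrium with it) and the silicon-based 1,3-elimination gives the nonstabilised carbonyl ylide 12, a four-π-electron C–O–C dipole, which adds to the electron-poor C3=C4 bond of 9 in a concerted, asynchronous, suprafacial 1,3-dipolar cycloaddition (dipole HOMO, dipolarophile LUMO). The closest known reaction type is the fluoride-triggered generation of carbonyl ylides from 1-chloroalkyl (trimethylsilyl)methyl ethers and their [3+2] cycloaddition to acrylates, maleates and other activated alkenes. Ring A, the new oxolane, is closed by this intermolecular [3+2] cycloaddition, both C–C bonds forming on one face of the alkene, so the bicycle is cis-fused. The ring-fusion carbons C1 and C5 of 13 are set by approach of the dipole to the face of 9 opposite to the aryl group on its S-configured C5, and C2 of 13 by the E geometry of the ylide in an exo transition state (ylide oxygen outside the lactone ring), which should keep the aryl group on the convex face, cis to the acetoxy group. The step needs regioselectivity, which the α-acyloxy acrylate polarisation of 9 should secure (the nucleophilic CH2 terminus bonds to the β-carbon C4 of 9, the oxocarbenium-like benzylic terminus to the acetoxy-bearing α-carbon C3). It also needs face selectivity, secured by the C5 aryl group, and preference of fluoride for silicon over the acidic C5–H of 9, which the excess of 11 and the low solubility of CsF should favour.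

Step 7
Reactants: 13 (1R,2R,5R,6S)-1-acetoxy-2,6-di-Ar-3,7-dioxabicyclo[3.3.0]octan-8-one
Product: 14 (2R,3S,4R)-2-Ar-4-[(S)-Ar(hydroxy)methyl]-3-(hydroxymethyl)oxolan-3-ol
Conditions: LiBH4, MeOH (2 equiv), THF, 0 °C to rt
Reagents that add atoms: none
Why: Borohydride reduction of the γ-lactone to the 1,4-diol with reductive loss of the tertiary acetate should leave the aryl sulfonates and all four stereocentres untouched.

Step 8
Reactants: 14 (2R,3S,4R)-2-Ar-4-[(S)-Ar(hydroxy)methyl]-3-(hydroxymethyl)oxolan-3-ol
Product: 15 (2R,3S,4S)-2-Ar-4-(Ar-carbonyl)-3-(hydroxymethyl)oxolan-3-ol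
Conditions: activated MnO2 (excess), CH2Cl2, rt
Reagents that add atoms: none
Why: Heterogeneous MnO2 oxidation is selective for the benzylic alcohol over the primary and tertiary aliphatic hydroxyl groups and erases the carbinol centre that has served to direct step 6.

Step 9
Reactants: 15 (2R,3S,4S)-2-Ar-4-(Ar-carbonyl)-3-(hydroxymethyl)oxolan-3-ol
Product: 18 (1S,2R,5R,6R)-2,6-di-Ar-3,7-dioxabicyclo[3.3.0]octan-1-ol, via cyclic hemiketal 16 (not isolated), via oxocarbenium ion 17 (not isolated)
Conditions: Et3SiH, BF3·OEt2, CH2Cl2, −78 to −20 °C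
Reagents that add atoms: none
Why: In this reductive etherification (ionic hydrogenation) the γ-hydroxy ketone closes to hemiketal 16, ionises to the aryl-substituted oxocarbenium ion 17 and takes hydride from the silane on the convex face of the cis-fused bicycle, anti to ring A, which places the new C6–H cis to C5–H and the aryl group endo (6R), while the electron-poor sulfonyloxyaryl groups should suppress ionisation of the benzylic ethers.

Step 10
Reactants: 18 (1S,2R,5R,6R)-2,6-di-Ar-3,7-dioxabicyclo[3.3.0]octan-1-ol
Product: 19 (1S,2R,5R,6R)-2,6-bis(4-hydroxy-3-methoxyphenyl)-3,7-dioxabicyclo[3.3.0]octan-1-ol (target)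
Conditions: LiN(i-Pr)2 (6 equiv), THF, −78 to 0 °C; then aq. NH4Cl
Reagents that add atoms: none
Why: The lithium amide deprotonates the S-methyl group of each aryl mesylate and sulfene is expelled with release of the phenoxide (E1cB cleavage of aryl methanesulfonates) at a temperature at which the benzylic ethers and their configurations should not be affected.

**Compound list**

1 | vanillin (4-hydroxy-3-methoxybenzaldehyde) | COc1cc(C=O)ccc1O | starting material
2 | 4-formyl-2-methoxyphenyl methanesulfonate | COc1cc(C=O)ccc1OS(C)(=O)=O | intermediate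
3 | ethyl 2-(bromomethyl)prop-2-enoate | CCOC(=O)C(=C)CBr | starting material
4 | ethyl (4S)-4-hydroxy-4-[4-(methanesulfonyloxy)-3-methoxyphenyl]-2-methylidenebutanoate | CCOC(=O)C(=C)C[C@H](O)c1ccc(OS(C)(=O)=O)c(OC)c1 | intermediate (not isolated)
5 | (5S)-5-[4-(methanesulfonyloxy)-3-methoxyphenyl]-3-methylideneoxolan-2-one | C=C1C[C@@H](c2ccc(OS(C)(=O)=O)c(OC)c2)OC1=O | intermediate
6 | spiro ozonide of 5 (1,2,4-trioxolane spiro-fused at C3 of the (5S)-lactone, spiro carbon undefined) | O=C1O[C@H](c2ccc(OS(C)(=O)=O)c(OC)c2)CC12OOCO2 | intermediate (not isolated)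
7 | (5S)-5-[4-(methanesulfonyloxy)-3-methoxyphenyl]oxolane-2,3-dione | O=C1C[C@@H](c2ccc(OS(C)(=O)=O)c(OC)c2)OC1=O | intermediate (not isolated)
8 | (5S)-3-hydroxy-5-[4-(methanesulfonyloxy)-3-methoxyphenyl]furan-2(5H)-one | OC1=C[C@@H](c2ccc(OS(C)(=O)=O)c(OC)c2)OC1=O | intermediate
9 | (5S)-5-[4-(methanesulfonyloxy)-3-methoxyphenyl]-2-oxo-2,5-dihydrofuran-3-yl acetate | CC(=O)OC1=C[C@@H](c2ccc(OS(C)(=O)=O)c(OC)c2)OC1=O | intermediate
10 | (trimethylsilyl)methanol | C[Si](C)(C)CO | starting material
11 | 4-{chloro[(trimethylsilyl)methoxy]methyl}-2-methoxyphenyl methanesulfonate (racemic) | COc1cc(C(Cl)OC[Si](C)(C)C)ccc1OS(C)(=O)=O | intermediate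
12 | (E)-carbonyl ylide ArCH=O(+)–CH2(−), Ar = 4-(methanesulfonyloxy)-3-methoxyphenyl | COc1cc(/C=[O+]/[CH2-])ccc1OS(C)(=O)=O | intermediate (not isolated)
13 | (1R,2R,5R,6S)-2,6-bis[4-(methanesulfonyloxy)-3-methoxyphenyl]-8-oxo-3,7-dioxabicyclo[3.3.0]octan-1-yl acetate | COc1cc([C@H]2OC[C@@H]3[C@@H](c4ccc(OS(C)(=O)=O)c(OC)c4)OC(=O)[C@]23OC(C)=O)ccc1OS(C)(=O)=O | intermediate
14 | (2R,3S,4R)-4-{(S)-hydroxy[4-(methanesulfonyloxy)-3-methoxyphenyl]methyl}-3-(hydroxymethyl)-2-[4-(methanesulfonyloxy)-3-methoxyphenyl]oxolan-3-ol | COc1cc([C@H]2OC[C@H]([C@H](O)c3ccc(OS(C)(=O)=O)c(OC)c3)[C@]2(O)CO)ccc1OS(C)(=O)=O | intermediate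
15 | (2R,3S,4S)-3-(hydroxymethyl)-4-[4-(methanesulfonyloxy)-3-methoxybenzoyl]-2-[4-(methanesulfonyloxy)-3-methoxyphenyl]oxolan-3-ol | COc1cc([C@H]2OC[C@H](C(=O)c3ccc(OS(C)(=O)=O)c(OC)c3)[C@]2(O)CO)ccc1OS(C)(=O)=O | intermediate
16 | (1S,2R,5S)-2,6-bis[4-(methanesulfonyloxy)-3-methoxyphenyl]-3,7-dioxabicyclo[3.3.0]octane-1,6-diol (cyclic hemiketal, both C6 epimers) | COc1cc([C@H]2OC[C@@H]3C(O)(c4ccc(OS(C)(=O)=O)c(OC)c4)OC[C@]23O)ccc1OS(C)(=O)=O | intermediate (not isolated)
17 | oxocarbenium ion from 16 (C6=O7 cation, C1, C2 and C5 as in 16) | COc1cc([C@H]2OC[C@@H]3C(c4ccc(OS(C)(=O)=O)c(OC)c4)=[O+]C[C@]23O)ccc1OS(C)(=O)=O | intermediate (not isolated)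
18 | (1S,2R,5R,6R)-2,6-bis[4-(methanesulfonyloxy)-3-methoxyphenyl]-3,7-dioxabicyclo[3.3.0]octan-1-ol | COc1cc([C@H]2OC[C@@H]3[C@H](c4ccc(OS(C)(=O)=O)c(OC)c4)OC[C@]23O)ccc1OS(C)(=O)=O | intermediate
19 | (1S,2R,5R,6R)-2,6-bis(4-hydroxy-3-methoxyphenyl)-3,7-dioxabicyclo[3.3.0]octan-1-ol | COc1cc([C@H]2OC[C@@H]3[C@H](c4ccc(O)c(OC)c4)OC[C@]23O)ccc1O | target

**Step count and risks**

Total step count: 10. Longest linear sequence: 9 steps (steps 1, 2, 3, 4, 6, 7, 8, 9, 10); step 5 is a one-step branch from 2.

Steps most likely to fail:

1. Step 6. Fluoride may act as a base on the acidic C5–H of 9 before the dipole is trapped. That would erode the only source of absolute configuration, or the resulting furanolate would be captured by 11. The exo preference at C2 and the regiochemistry may also be incomplete; the exo preference is the least secure element of the step. The fallback sets out from 9 (with aldehyde 2) and comes back at 13. It forms the dipole without fluoride or base. Slow addition of tert-butyl diazoacetate to 2 and 9 with Rh2(OAc)4 in CH2Cl2 at rt should give a rhodium carbene that is captured by the aldehyde oxygen. The ester-stabilised carbonyl ylide should add to 9 in the same sense and give the tert-butyl ester cycloadduct F1, which carries the ester on C4 as a traceless group. CF3CO2H in CH2Cl2 should free the C4 carboxylic acid F2. Photoredox hydrodecarboxylation of this α-alkoxy acid (9-mesityl-10-methylacridinium tetrafluoroborate, diphenyl disulfide and 2,6-lutidine in catalytic amounts, CF3CH2OH, blue light) should return 13.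

2. Step 9. Hydride may reach the wrong face of 17, the hemiketal may lose water under acid toward a furan, or ring A may open by ionisation at C2. The fallback sets out from 14, skips steps 8 and 9, and comes back at 18. It replaces the oxidation and reduction by a stereospecific SN2 ring closure with inversion at the benzylic carbinol. TBSCl and imidazole in DMF at 0 °C should silylate only the primary alcohol and give the primary silyl ether F3. MsCl and Et3N in CH2Cl2 at −20 °C should give the benzylic methanesulfonate F4. Bu4NF in THF at 0 °C should remove the silyl group, and the primary alkoxide should displace the mesylate in a 5-exo-tet closure with inversion, which makes the C6 aryl endo and gives 18.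

3. Step 8. The vicinal tertiary and primary diol may be cleaved oxidatively, and the electron-poor benzylic alcohol may oxidise slowly. The fallback sets out from 14 and comes back at 15. 2,2-Dimethoxypropane with pyridinium p-toluenesulfonate in acetone should mask the 1,2-diol as the acetonide F5. Dess–Martin periodinane in CH2Cl2 should then oxidise the only free hydroxyl to the keto acetonide F6. Aqueous acetic acid in THF should remove the acetonide and give 15.

**Further compounds**

F1 | step 6 | tert-butyl 1-acetoxy-2,6-bis[4-(methanesulfonyloxy)-3-methoxyphenyl]-8-oxo-3,7-dioxabicyclo[3.3.0]octane-4-carboxylate (C4 undefined, other centres as in 13) | COc1cc([C@H]2OC(C(=O)OC(C)(C)C)[C@@H]3[C@@H](c4ccc(OS(C)(=O)=O)c(OC)c4)OC(=O)[C@]23OC(C)=O)ccc1OS(C)(=O)=O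
F2 | step 6 | 1-acetoxy-2,6-bis[4-(methanesulfonyloxy)-3-methoxyphenyl]-8-oxo-3,7-dioxabicyclo[3.3.0]octane-4-carboxylic acid (C4 undefined, other centres as in 13) | COc1cc([C@H]2OC(C(=O)O)[C@@H]3[C@@H](c4ccc(OS(C)(=O)=O)c(OC)c4)OC(=O)[C@]23OC(C)=O)ccc1OS(C)(=O)=O
F3 | step 9 | primary tert-butyldimethylsilyl ether of 14 | COc1cc([C@H]2OC[C@H]([C@H](O)c3ccc(OS(C)(=O)=O)c(OC)c3)[C@]2(O)CO[Si](C)(C)C(C)(C)C)ccc1OS(C)(=O)=O
F4 | step 9 | benzylic (S)-methanesulfonate of F3 | COc1cc([C@H]2OC[C@H]([C@H](OS(C)(=O)=O)c3ccc(OS(C)(=O)=O)c(OC)c3)[C@]2(O)CO[Si](C)(C)C(C)(C)C)ccc1OS(C)(=O)=O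
F5 | step 8 | acetonide of 14 across the C3 hydroxyl and the hydroxymethyl group (2,2-dimethyl-1,3-dioxolane spiro-fused at C3 of the oxolane) | COc1cc([C@H]2OC[C@H]([C@H](O)c3ccc(OS(C)(=O)=O)c(OC)c3)[C@]24COC(C)(C)O4)ccc1OS(C)(=O)=O
F6 | step 8 | aryl ketone of F5 (acetonide of 15) | COc1cc([C@H]2OC[C@H](C(=O)c3ccc(OS(C)(=O)=O)c(OC)c3)[C@]24COC(C)(C)O4)ccc1OS(C)(=O)=O
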